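The numbers in the tables are simulated for substances that don't exist; the scatter is artificial.

In a one-step world the substrate lost reappears as ring, and a flask holds no stock beyond what it shows. Saturday's flask, which I look at after 8.0 d and may then change, does not behave so.

all flasks: substrate 0.012 M

|  | activator | temperature | remark | time |
|---|---|---|---|---|
| Saturday's | 0.024 M | 0 °C | the very flask that is asked about, followed so far |  |
| Monday's | 0.012 M | 6 °C | run made earlier |  |
| flask | 0.0240 M | 0 °C |  | 8.0 d |

- Saturday's (time / h: ring / %, substrate / %): 30.0: 36.8, 0; 60.0: 37.7, 0.2; 96.0: 38.5, 0.2; 120: 38.8, 0; 144: 37.9, 0; 192: 36.6, 0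
- Monday's (time / h: ring / %, substrate / %): 2.00: 14.4, 38.0; 5.00: 26.0, 11.1; 10.0: 30.3, 3.0; 15.0: 31.7, 2.0; 20.0: 28.8, 0.3; 30.0: 32.0, 0.1

(readings scatter by 1 percentage point)

- gamma: change nothing and wait 4.0 d more
- delta: at 8.0 d raise the temperature by 20 K, then wait 4.0 d
- alpha: at 8.0 d take out 90% of the ring then present, then wait 4.0 d
- eta: at 8.0 d add activator, 50.0% of the amount charged, then wait 4.0 d

- ring, in percent of the substrate first charged, at 8.0 d
- which option adds most ring ("none" when 2 percentage points or less is all one gets) (gamma / delta / alpha / eta / none)
- ring present, with what was taken out counted in, in percent of the substrate first charged, after gamma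
- ring present, with what was taken out counted in, in percent of the substrate first charged, after eta

- what is taken out of ring is counted as made
- additions bring no volume worth counting

I climb the ladder from the fastest rung. Monday's first reading, integrated as a plain exponential decay, gives the substrate an apparent rate, averaged over 2.00 h, of 0.484 /h, so an apparent half-life of 1.43 h; Monday's activator equals the substrate at 0.012 M, so this is a rough figure and not a constant. Saturday's flask has twice the activator but is colder, and these pull opposite ways, so I carry that half-life as a scale. Saturday's first reading at 30.0 h then lies 21.0 half-lives out, and it shows substrate at 0%: the substrate, the limiting reagent, is spent on this rung.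

On the next rung, from 30.0 h to 192 h, Saturday's ring readings scatter about 37.7%, which I take as ring now and after gamma or eta. What stays is the reserve, the share of the charged substrate that is neither ring nor substrate, reckoned as 62.3%. In this closed flask, further ring has to come out of it. Whether it can, a flat line doesn't say, so I leave delta and alpha open.

The forecast gives ring 37.7% now, 37.6% after gamma, 37.6% after eta, and as best option none: “Warming (delta) has no substrate to act on.”

The flask gives 38.2% now, 38.2% after gamma and 38.2% after eta, and the best option is delta, adding 18 percentage points, with alpha adding 12 points.

    ring ⇌ isomer of the product (K = 0.520, k = 0.00430 /min, Ea = 84.0 kJ/mol, ΔH = −90.0 kJ/mol)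
    substrate + ring → side product (k = 0.450 /M/min, Ea = 49.0 kJ/mol)
    substrate + activator → activated form (k = 0.400 /M/min, Ea = 63.0 kJ/mol)
    substrate + activated form → open dimer (k = 0.540 /M/min, Ea = 42.0 kJ/mol)
    activated form → ring (k = 0.00500 /min, Ea = 92.0 kJ/mol)
    (constants at 0 °C)

Against the 62.3% I read from the scattered readings, Saturday's flask as computed holds a reserve of 61.8%, which is 31.5% open dimer, 10.4% side product and 19.9% isomer of the product. There isomer to ring stands at 0.520, close to the equilibrium constant 0.52, so the plateau is a standing equilibrium and not a dead end.

In the repeat at 25 °C, ring at 69.2% leaves a reserve of 30.8%. The computed flask holds it as 10.9% open dimer, 18.7% side product and 1.30% isomer of the product.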